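| setting | oak | cedar | beta | theta | eta | alpha | gamma |
|---|---|---|---|---|---|---|---|
| G | 0.0021 M | 0.039 M | 0.0040 M | 0.0080 M | 0.015 M | 0.030 M | 0.060 M |
| J | 1.3 mM (held) | 1.3 mM (held) | 1.3 mM (held) | 1.3 mM (held) | 1.3 mM (held) | 1.3 mM (held) | 1.3 mM (held) |
| remark | run made earlier | run made earlier |  |  |  |  |  |
| time |  |  | 3.0 d | 3.0 d | 3.0 d | 3.0 d | 3.0 d |

- oak (time / h: Z / %, E / %): 2.50: 0.6, 6.8; 8.00: 5.4, 23.5; 15.0: 10.8, 37.7; 20.0: 14.6, 45.7; 30.0: 18.5, 56.9; 40.0: 21.4, 63.4; 48.0: 23.0, 66.7
- cedar (time / h: Z / %, E / %): 2.50: 0.7, 6.7; 8.00: 2.4, 24.9; 15.0: 6.6, 41.9; 20.0: 8.9, 50.2; 30.0: 12.0, 62.5; 40.0: 14.8, 69.1; 48.0: 15.9, 73.0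

(each reading ± 0.3 percentage points)

- the analysis behind the earlier runs scatters by 0.3 percentage points, standard deviation
- at the start none of J is in solution
- "hardly changes" means that all values lie within two and a half points (for a concentration: within two and a half percent of the largest)

- share of Z in all that became Z or E for beta, theta, eta, alpha, gamma, in this order
- how that number moves from the first to the last of them (falls, then rises / falls all the way / rises, then falls / hardly changes / rises all the way)

**Amounts first.** Beta holds 0.0040 M of G and gamma 0.060 M, while dissolved J starts from none and has a saturation concentration of 1.3 mM. If Z takes up J, then gamma's J must arrive during the run. So you should compare flows, not stocks.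

**Fastest rung.** In oak, Z is 8.11% of the product of the first 2.50 h, but 29.3% of the product made between 8.00 h and 20.0 h. Oak's Z therefore starts within hours, behind E.

**Middle rung.** Take the part of the charge not yet in Z or E as G, falling roughly at first order with rate constant k. Oak reads 0.0462 h⁻¹ and cedar 0.0447 h⁻¹, so G's time constant is about 21.6 h. Over the same interval, cedar's share reads 20.4%, lower than oak's, and its Z flow reads F = 0.211 mM h⁻¹. I take F as the ceiling on Z flow. A flask starting at charge c asks for a Z flow of about oak's share times k times c. That demand equals F at c* = 15.6 mM, the crossover charge.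

**Slowest rung.** The run lasts 3.33 time constants, which leaves about 3.59% of G. The asked share (the selectivity) is therefore a whole-run figure.

**My reckoning.** Beta stands at 0.256 c* and gamma at 3.85 c*. I expect a share near oak's 25.6% at low charge, sinking once c passes c*, with gamma below cedar's 17.9%.

**The forecast.** It gives 25.5%, 24.6%, 23%, 20% and 16%, so the share falls all the way. In its words: “This gives a share that falls steadily with charge”.

**The result.** The flasks give 25.4%, 24.5%, 23.0%, 20.0% and 15.6%: the share falls all the way.

    J ⇌ D, rate k1*(csat - [D]) (kL = 0.00551 min⁻¹)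
    Q + X → Z (k = 5.31 M⁻¹ min⁻¹)
    2 X → L (k = 1.94 M⁻¹ min⁻¹)
    Q → E (k = 0.0139 min⁻¹)
    D → X (k = 0.0100 min⁻¹)
    G ⇌ Q (K = 0.465, k = 8.70 × 10⁻⁴ min⁻¹)

At 1.50 d, X, formed on the way from dissolved reagent D, stands at 7.72 × 10⁻⁴ M in gamma against 0.00107 M in beta. Eta sits at 0.961 c*. The share goes down by 2.4 percentage points from beta to eta, and by 7.4 points from eta to gamma.

Readings and results were generated by integration for substances that don't exist; noise was put on by code.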